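**Strategy.** The route rests on cutting the quinone ring of the naphthazarin at C1–C8a and C4–C4a. C1–C4, with the C2 side chain and its (R) carbinol already in place, are the four carbons of a 3-substituted furan. C4a–C8a, with both oxygens, are symmetric 3,6-dimethoxybenzyne. One aryne–furan [4+2] cycloaddition forms both bonds and closes the carbocycle under a transient 1,4-oxygen bridge, which is later opened to a naphthol and oxidised to the quinone. The furan precursor carries the (R,E)-allylic carbinol as its tert-butyldimethylsilyl ether and the tertiary alcohol as a triethylsilyl ether; the (R)-2-methylbutanoyl group is attached in the last step.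

Key step: step 4

Assumptions and remarks on the chemistry:
- TES = triethylsilyl, TBS = tert-butyldimethylsilyl.
- Both stereocentres of the target are R (the side-chain carbinol C1′ and C2 of the acyl group).
- The two rings of a naphthazarin exchange quinone and hydroquinone character by fast tautomerism, so 18, 19 and 22 are drawn as the tautomer of the target SMILES.
- Compound 11 is a mixture of the two bridgehead diastereomers and is drawn without bridgehead descriptors.

Step 1
Reactants: 1 2-methylbut-3-yn-2-ol
Product: 2 triethyl[(2-methylbut-3-yn-2-yl)oxy]silane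
Conditions: TESCl, imidazole, DMAP (cat.), DMF, rt
Reagents that add atoms: chlorotriethylsilane, CC[Si](Cl)(CC)CC
Why: Imidazole-promoted O-silylation of the unhindered tertiary propargylic alcohol masks the acidic OH before the organoborane, organozinc and amide-base steps; no stereocentre is involved.

Step 2
Reactants: 2 triethyl[(2-methylbut-3-yn-2-yl)oxy]silane; 3 furan-3-carbaldehyde
Product: 6 (1R,2E)-1-(furan-3-yl)-4-methyl-4-(TESO)pent-2-en-1-ol, via alkenylborane 4 (not isolated), via alkenylzinc 5 (not isolated)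
Conditions: Cy2BH (from BH3·SMe2 and cyclohexene), toluene, 0 °C → rt; Me2Zn, −78 °C; (+)-3-exo-morpholinoisoborneol (5 mol %), then 3, −20 → 0 °C; aq. NH4Cl
Reagents that add atoms: none
Why: Syn hydroboration of the terminal alkyne fixes the E alkene, boron-to-zinc exchange gives alkenylzinc 5, and the zinc amino-alkoxide catalyst should deliver the alkenyl group to the Re face of the aldehyde (catalytic enantioselective alkenylzinc addition; the mirror-image ligand is the one that gives Si-face addition to aromatic aldehydes), which sets the (R) carbinol.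

Step 3
Reactants: 6 (1R,2E)-1-(furan-3-yl)-4-methyl-4-(TESO)pent-2-en-1-ol
Product: 7 3-[(1R,2E)-1-(TBSO)-4-methyl-4-(TESO)pent-2-en-1-yl]furan
Conditions: TBSCl, imidazole, DMF, rt
Reagents that add atoms: tert-butylchlorodimethylsilane, CC(C)(C)[Si](C)(C)Cl
Why: Imidazole-promoted silylation of the secondary alcohol leaves the stereocentre untouched; TBS is preferred to TES here because this ether must outlast amide base, catalytic acid, zinc/anhydride and tetravalent cerium, and its bulk shields the carbinol C–H.

Step 4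
Reactants: 7 3-[(1R,2E)-1-(TBSO)-4-methyl-4-(TESO)pent-2-en-1-yl]furan; 8 2-chloro-1,4-dimethoxybenzene
Product: 11 2-[(1R,2E)-1-(TBSO)-4-methyl-4-(TESO)pent-2-en-1-yl]-5,8-dimethoxy-1,4-dihydro-1,4-epoxynaphthalene (both bridgehead diastereomers), via aryllithium 9 (not isolated), via aryne 10 (not isolated)
Conditions: 8 (3 equiv), LiN(iPr)2 (2.8 equiv, added over 1 h), THF (0.5 M in 7), −78 °C → rt
Reagents that add atoms: none
Why: The amide base removes the proton between Cl and OMe of 8 to give aryllithium 9, which loses LiCl on warming to the symmetric aryne 10; the electron-rich furan of 7 then adds across its C2 and C5 in a concerted [4+2] cycloaddition, the standard aryne–furan Diels–Alder route to 7-oxabenzonorbornadienes. This single intermolecular annulation forms C1–C8a and C4–C4a and so closes the six-membered carbocycle together with its 1,4-oxygen bridge. The two bridgehead carbons are new stereocentres, cis to each other by the geometry of the bridge and uncontrolled relative to the side-chain centre, which does not matter because both are destroyed on aromatisation in step 5. No regioselectivity is needed since 10 is symmetric. The selectivity that matters is furan against amine for the aryne: 8 and base are used in threefold excess over 7 at high concentration, and the base is kept below the amount of 8 so that no free amide remains to attack the doubly allylic carbinol C–H, which the TBS group also shields, so the (R) centre should stay intact.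

Step 5
Reactants: 11 2-[(1R,2E)-1-(TBSO)-4-methyl-4-(TESO)pent-2-en-1-yl]-5,8-dimethoxy-1,4-dihydro-1,4-epoxynaphthalene
Product: 14 2-[(1R,2E)-1-(TBSO)-4-methyl-4-(TESO)pent-2-en-1-yl]-5,8-dimethoxynaphthalene-1,4-dione, via naphthol 12 (not isolated), via naphthol 13 (not isolated)
Conditions: camphorsulfonic acid (10 mol %), CH2Cl2, 0 °C; then (KSO3)2NO, KH2PO4/Na2HPO4 buffer (pH 7), Bu4NHSO4 (cat.), H2O/CH2Cl2, rt
Reagents that add atoms: potassium nitrosodisulfonate, [K+].[K+].[O]N(S(=O)(=O)[O-])S(=O)(=O)[O-]
Why: Catalytic anhydrous acid ionises one bridgehead C–O bond to a methoxy-stabilised allylic benzylic cation, and hydride shift with tautomerisation gives naphthols 12 and 13 (acid isomerisation of 7-oxabenzonorbornadienes, with the silyl ethers safe because no nucleophilic solvent is present), after which Teuber oxidation under phase transfer should convert either naphthol at its free para position into the same 1,4-quinone.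

Step 6
Reactants: 14 2-[(1R,2E)-1-(TBSO)-4-methyl-4-(TESO)pent-2-en-1-yl]-5,8-dimethoxynaphthalene-1,4-dione
Product: 16 2-[(1R,2E)-1-(TBSO)-4-methyl-4-(TESO)pent-2-en-1-yl]-5,8-dimethoxynaphthalene-1,4-diyl diacetate, via hydroquinone 15 (not isolated)
Conditions: Zn dust, Ac2O, pyridine, DMAP (cat.), CH2Cl2, rt
Reagents that add atoms: acetic anhydride, CC(=O)OC(C)=O
Why: Reductive acetylation (zinc reduces the quinone to hydroquinone 15, which is acetylated at once) should be clean because the benzylic silyloxy group, unlike an ester, is too poor a leaving group to be expelled from the electron-rich hydroquinone, and the two acetates deactivate this ring for the next step.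

Step 7
Reactants: 16 2-[(1R,2E)-1-(TBSO)-4-methyl-4-(TESO)pent-2-en-1-yl]-5,8-dimethoxynaphthalene-1,4-diyl diacetate
Product: 17 6-[(1R,2E)-1-(TBSO)-4-methyl-4-(TESO)pent-2-en-1-yl]-1,4-dioxo-1,4-dihydronaphthalene-5,8-diyl diacetate
Conditions: (NH4)2Ce(NO3)6 (2.5 equiv), MeCN/H2O (4:1), 0 °C, 15 min
Reagents that add atoms: water, O
Why: Oxidative demethylation of the p-dimethoxyarene by tetravalent cerium (two one-electron oxidations, water as oxygen donor, methanol leaving) should occur only in the methoxy ring because the diacetoxy ring is electron-poor, which moves the quinone into the former aryne ring and leaves the other two oxygens as cleavable acetates.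

Step 8
Reactants: 17 6-[(1R,2E)-1-(TBSO)-4-methyl-4-(TESO)pent-2-en-1-yl]-1,4-dioxo-1,4-dihydronaphthalene-5,8-diyl diacetate
Product: 18 2-[(1R,2E)-1-(TBSO)-4-methyl-4-(TESO)pent-2-en-1-yl]-5,8-dihydroxynaphthalene-1,4-dione
Conditions: K2CO3 (2.5 equiv), degassed MeOH, 0 °C; then aq. NaH2PO4
Reagents that add atoms: none
Why: Base-mediated methanolysis (transesterification) of the two activated aryl acetates should be fast at 0 °C, the liberated dihydroxyquinone tautomerises to the naphthazarin drawn, and both silyl ethers are stable to carbonate in methanol.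

Step 9
Reactants: 18 2-[(1R,2E)-1-(TBSO)-4-methyl-4-(TESO)pent-2-en-1-yl]-5,8-dihydroxynaphthalene-1,4-dione
Product: 19 5,8-dihydroxy-2-[(1R,2E)-1,4-dihydroxy-4-methylpent-2-en-1-yl]naphthalene-1,4-dione
Conditions: HF·pyridine, pyridine/THF, 0 °C → rt
Reagents that add atoms: none
Why: Fluoride-driven desilylation with pyridine-buffered HF breaks only Si–O bonds, so the carbinol configuration is retained and the cation-forming acids or strong bases that the allylic alcohols and the naphthazarin would not tolerate are avoided.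

Step 10
Reactants: 19 5,8-dihydroxy-2-[(1R,2E)-1,4-dihydroxy-4-methylpent-2-en-1-yl]naphthalene-1,4-dione; 20 (2R)-2-methylbutanoic acid
Product: 22 (1R,2E)-1-(5,8-dihydroxy-1,4-dioxo-1,4-dihydronaphthalen-2-yl)-4-hydroxy-4-methylpent-2-en-1-yl (2R)-2-methylbutanoate, via O-acylisourea 21 (not isolated)
Conditions: 20 (1.5 equiv), DCC, DMAP (0.1 equiv), CH2Cl2, 0 °C
Reagents that add atoms: none
Why: Steglich esterification through O-acylisourea 21 should acylate only the secondary alcohol, since the tertiary alcohol is too hindered and the peri-hydroxyls are locked in hydrogen bonds to the quinone carbonyls (a selectivity well known for naphthazarin carbinols), and both stereocentres are retained because the carbinol C–O bond is not broken and the α-branched acyl donor is activated under mild, non-enolising conditions.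

**Compound list**

1 | 2-methylbut-3-yn-2-ol | CC(C)(O)C#C | starting material
2 | triethyl[(2-methylbut-3-yn-2-yl)oxy]silane | CC[Si](CC)(CC)OC(C)(C)C#C | intermediate
3 | furan-3-carbaldehyde (3-furaldehyde) | O=Cc1ccoc1 | starting material
4 | dicyclohexyl[(1E)-3-methyl-3-(triethylsilyloxy)but-1-en-1-yl]borane | CC[Si](CC)(CC)OC(C)(C)/C=C/B(C1CCCCC1)C1CCCCC1 | intermediate
5 | methyl[(1E)-3-methyl-3-(triethylsilyloxy)but-1-en-1-yl]zinc | C[Zn]/C=C/C(C)(C)O[Si](CC)(CC)CC | intermediate
6 | (1R,2E)-1-(furan-3-yl)-4-methyl-4-(triethylsilyloxy)pent-2-en-1-ol | O[C@H](/C=C/C(C)(C)O[Si](CC)(CC)CC)c1ccoc1 | intermediate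
7 | 3-[(1R,2E)-1-(tert-butyldimethylsilyloxy)-4-methyl-4-(triethylsilyloxy)pent-2-en-1-yl]furan | CC(C)(C)[Si](C)(C)O[C@H](/C=C/C(C)(C)O[Si](CC)(CC)CC)c1ccoc1 | intermediate
8 | 2-chloro-1,4-dimethoxybenzene | COc1ccc(OC)c(Cl)c1 | starting material
9 | (2-chloro-3,6-dimethoxyphenyl)lithium | COc1ccc(OC)c(Cl)c1[Li] | intermediate
10 | 3,6-dimethoxybenzyne (1,4-dimethoxy-2,3-didehydrobenzene) | COC1=CC=C(OC)C#C1 | intermediate
11 | 2-[(1R,2E)-1-(tert-butyldimethylsilyloxy)-4-methyl-4-(triethylsilyloxy)pent-2-en-1-yl]-5,8-dimethoxy-1,4-dihydro-1,4-epoxynaphthalene, both bridgehead diastereomers | CC(C)(C)[Si](C)(C)O[C@H](/C=C/C(C)(C)O[Si](CC)(CC)CC)C1=CC2OC1c1c(OC)ccc(OC)c12 | intermediate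
12 | 2-[(1R,2E)-1-(tert-butyldimethylsilyloxy)-4-methyl-4-(triethylsilyloxy)pent-2-en-1-yl]-5,8-dimethoxynaphthalen-1-ol | CC(C)(C)[Si](C)(C)O[C@H](/C=C/C(C)(C)O[Si](CC)(CC)CC)c1ccc2c(OC)ccc(OC)c2c1O | intermediate
13 | 3-[(1R,2E)-1-(tert-butyldimethylsilyloxy)-4-methyl-4-(triethylsilyloxy)pent-2-en-1-yl]-5,8-dimethoxynaphthalen-1-ol | CC(C)(C)[Si](C)(C)O[C@H](/C=C/C(C)(C)O[Si](CC)(CC)CC)c1cc(O)c2c(OC)ccc(OC)c2c1 | intermediate
14 | 2-[(1R,2E)-1-(tert-butyldimethylsilyloxy)-4-methyl-4-(triethylsilyloxy)pent-2-en-1-yl]-5,8-dimethoxynaphthalene-1,4-dione | CC(C)(C)[Si](C)(C)O[C@H](/C=C/C(C)(C)O[Si](CC)(CC)CC)C1=CC(=O)c2c(OC)ccc(OC)c2C1=O | intermediate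
15 | 2-[(1R,2E)-1-(tert-butyldimethylsilyloxy)-4-methyl-4-(triethylsilyloxy)pent-2-en-1-yl]-5,8-dimethoxynaphthalene-1,4-diol | CC(C)(C)[Si](C)(C)O[C@H](/C=C/C(C)(C)O[Si](CC)(CC)CC)c1cc(O)c2c(OC)ccc(OC)c2c1O | intermediate
16 | 2-[(1R,2E)-1-(tert-butyldimethylsilyloxy)-4-methyl-4-(triethylsilyloxy)pent-2-en-1-yl]-5,8-dimethoxynaphthalene-1,4-diyl diacetate | CC(C)(C)[Si](C)(C)O[C@H](/C=C/C(C)(C)O[Si](CC)(CC)CC)c1cc(OC(C)=O)c2c(OC)ccc(OC)c2c1OC(C)=O | intermediate
17 | 6-[(1R,2E)-1-(tert-butyldimethylsilyloxy)-4-methyl-4-(triethylsilyloxy)pent-2-en-1-yl]-1,4-dioxo-1,4-dihydronaphthalene-5,8-diyl diacetate | CC(C)(C)[Si](C)(C)O[C@H](/C=C/C(C)(C)O[Si](CC)(CC)CC)c1cc(OC(C)=O)c2C(=O)C=CC(=O)c2c1OC(C)=O | intermediate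
18 | 2-[(1R,2E)-1-(tert-butyldimethylsilyloxy)-4-methyl-4-(triethylsilyloxy)pent-2-en-1-yl]-5,8-dihydroxynaphthalene-1,4-dione | CC(C)(C)[Si](C)(C)O[C@H](/C=C/C(C)(C)O[Si](CC)(CC)CC)C1=CC(=O)c2c(O)ccc(O)c2C1=O | intermediate
19 | 5,8-dihydroxy-2-[(1R,2E)-1,4-dihydroxy-4-methylpent-2-en-1-yl]naphthalene-1,4-dione | O[C@H](/C=C/C(C)(C)O)C1=CC(=O)c2c(O)ccc(O)c2C1=O | intermediate
20 | (2R)-2-methylbutanoic acid | CC[C@@H](C)C(=O)O | starting material
21 | N,N'-dicyclohexyl-O-[(2R)-2-methylbutanoyl]isourea | CC[C@@H](C)C(=O)OC(=NC1CCCCC1)NC1CCCCC1 | intermediate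
22 | (1R,2E)-1-(5,8-dihydroxy-1,4-dioxo-1,4-dihydronaphthalen-2-yl)-4-hydroxy-4-methylpent-2-en-1-yl (2R)-2-methylbutanoate | CC[C@@H](C)C(=O)O[C@H](/C=C/C(C)(C)O)C1=CC(=O)c2c(O)ccc(O)c2C1=O | target

**Totals**

Total step count: 10
Longest linear sequence: 10 steps (steps 1–10, from 1)

**Three steps most likely to fail**

1. Step 4 (key step). The aryne may be consumed by diisopropylamine or by aryllithium 9 faster than by the furan, or residual strong base may degrade the side chain, so that conversion of 7 stays low. The fallback generates the same aryne without any amine. Commercial 2-bromo-1,4-dimethoxybenzene is lithiated between Br and OMe (LiN(iPr)2, THF, −78 °C) and quenched with I2 to give 2-bromo-3-iodo-1,4-dimethoxybenzene F1. Iodine–lithium exchange of F1 with n-BuLi in toluene/THF at −78 °C in the presence of 7, followed by warming, should release aryne 10 by loss of LiBr and give the cycloadduct. This fallback sets out from 7 and comes back to the route at 11.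

2. Step 5. The acid stage may ionise the silyloxy side chain, and in the radical oxidation the hindered para position of the 3-substituted naphthol may be passed over in favour of ortho attack. The fallback isolates the naphthols 12 and 13 after the acid stage and replaces the radical oxidation by an ionic two-electron oxidation. PhI(OAc)2 in MeOH at 0 °C converts para-unsubstituted phenols into p-quinone monoketals, here 2-substituted 4,4,5,8-tetramethoxynaphthalen-1(4H)-one F2 from 12 and its 3-substituted isomer F3 from 13. Oxalic acid on wet silica should hydrolyse both ketals to the same quinone. This fallback sets out from 11 and comes back at 14.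

3. Step 10. The free peri-hydroxyls may compete for the acyl donor, or the activated acid may rearrange to the N-acylurea, on the most advanced and least robust intermediate. The fallback acylates before the phenols are unmasked. From 17, HF·pyridine gives the diol diacetate 6-[(1R,2E)-1,4-dihydroxy-4-methylpent-2-en-1-yl]-1,4-dioxo-1,4-dihydronaphthalene-5,8-diyl diacetate F4. DCC/DMAP with 20 then gives its (2R)-2-methylbutanoate F5 with no free phenol present. Brief K2CO3/MeOH at 0 °C should remove only the two aryl acetates, which are far more labile than the α-branched secondary ester. This fallback sets out from 17 and comes back at 22.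

**Further compounds**

F1 | step 4 | 2-bromo-3-iodo-1,4-dimethoxybenzene | COc1ccc(OC)c(I)c1Br
F2 | step 5 | 2-[(1R,2E)-1-(tert-butyldimethylsilyloxy)-4-methyl-4-(triethylsilyloxy)pent-2-en-1-yl]-4,4,5,8-tetramethoxynaphthalen-1(4H)-one | CC(C)(C)[Si](C)(C)O[C@H](/C=C/C(C)(C)O[Si](CC)(CC)CC)C1=CC(OC)(OC)c2c(OC)ccc(OC)c2C1=O
F3 | step 5 | 3-[(1R,2E)-1-(tert-butyldimethylsilyloxy)-4-methyl-4-(triethylsilyloxy)pent-2-en-1-yl]-4,4,5,8-tetramethoxynaphthalen-1(4H)-one | CC(C)(C)[Si](C)(C)O[C@H](/C=C/C(C)(C)O[Si](CC)(CC)CC)C1=CC(=O)c2c(OC)ccc(OC)c2C1(OC)OC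
F4 | step 10 | 6-[(1R,2E)-1,4-dihydroxy-4-methylpent-2-en-1-yl]-1,4-dioxo-1,4-dihydronaphthalene-5,8-diyl diacetate | O[C@H](/C=C/C(C)(C)O)c1cc(OC(C)=O)c2C(=O)C=CC(=O)c2c1OC(C)=O
F5 | step 10 | (1R,2E)-1-(1,4-diacetoxy-5,8-dioxo-5,8-dihydronaphthalen-2-yl)-4-hydroxy-4-methylpent-2-en-1-yl (2R)-2-methylbutanoate | CC[C@@H](C)C(=O)O[C@H](/C=C/C(C)(C)O)c1cc(OC(C)=O)c2C(=O)C=CC(=O)c2c1OC(C)=O
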